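## Structural features

Didemnimide D (10) consists of three rings joined only by two C(sp2)–C(sp2) single bonds. A 6-bromo-1H-indole (ring A) is bound through its C3 to C3 of a central 1H-pyrrole-2,5-dione (maleimide, ring B: N1, C2, C3, C4, C5), and a 1-methylimidazole (ring C) is bound through its C5 to C4 of ring B. The molecule has no stereocentre, and its only non-aromatic double bond, C3=C4 of ring B, is held cis by the five-membered ring, so no configuration has to be controlled in the target. The fragile or interfering groups are:
- the C6–Br bond of ring A, which is lost to zerovalent palladium or nickel on heating, to halogen–metal exchange and to hydrogenolysis;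
- the two acidic N–H groups (imide and indole);
- the basic, metal-binding N3 of ring C;
- the imide itself, a Michael acceptor that opens with hard nucleophiles.

The 1,5-pattern of ring C (methyl on the nitrogen next to the point of attachment) cannot be set reliably by late N-methylation, which favours the less hindered 1,4-isomer, so it is best brought in with a building block. The real difficulty is the fully substituted, unsymmetrical C3=C4 bond: two different, electron-rich, nitrogen-bearing heteroaryl groups must sit on neighbouring carbons of an electron-poor ring, without homodimeric products and without harm to C6–Br. The key step exploits the fact that C3 and C4 with their two heteroaryl groups are a masked diheteroaryl alkyne, while the rest of ring B, C2(=O)–N1(H)–C5(=O), consists of nothing but two molecules of carbon monoxide and one of ammonia. Because that chain is locally symmetrical, an unsymmetrical alkyne can give only one constitutional isomer when ring B is laid over it.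

## Logic of the disconnections

**10 to 9.** No skeletal bond is cut; the π bond C3=C4 of ring B in 10 is exchanged for the C3–H and C4–H bonds of 9. The reason is the balance of oxidation levels. The atoms of 6, two molecules of 7 and one of 8 add up exactly to 9, two hydrogens above 10, so the ring-forming step can be redox-neutral and needs no oxidant beside a low-valent metal. The price is two transient stereocentres; the gain is that the next cut becomes possible. The forward step must remove only these two hydrogens, each activated by an imide carbonyl and a heteroarene. It must not oxidise ring A or join rings A and C.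

**9 to 6 + 7 + 7 + 8 (key disconnection).** Four of the five bonds of ring B are cut at once: C2–C3, C4–C5, N1–C2 and N1–C5. In one sentence: ring B is built in a single operation from 6, two molecules of 7 and one of 8. The cut is placed here because only the C3–C4 bond carries the unsymmetry of the target, and it is the one bond that is kept. A three-ring array with a tetrasubstituted alkene goes back to a linear compound whose two ends are joined one at a time. The unsymmetry therefore costs nothing, and no regioisomer is possible. The forward step demands a metal that binds an electron-rich triple bond in the presence of nitrogen donors, inserts 7 twice and not once, and leaves C6–Br alone.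

**6 to 5, and 5 to 3 + 4.** 5 differs from 6 only by the carbamate on N1 of ring A, which is added in the retrosynthetic sense because the halide partner needs it. The bond cut is C3(ring A)–C(sp). This divides the molecule into its two heteroaromatic halves, and 4 already carries the 1,5-pattern of ring C and both carbons that become C3 and C4 of ring B. The forward sp–sp2 coupling must distinguish the C3–halogen bond of 3 from C6–Br, which calls for the heavier halogen at C3 and room temperature.

**3 to 2 to 1.** The N1–carbamate bond and the C3–I bond are cut. Both are simple functionalisations of the most nucleophilic positions of 1, which already bears the bromine at C6. No regiochemical problem of the benzenoid ring has to be solved. The forward steps must be run without delay, because 2 is sensitive.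

## Other disconnections considered

**Alternative 1:** (the first that comes to mind) Cut of the C3=C4 double bond and of one N–C(=O) bond of ring B.
- Forward key step: a Perkin-type condensation with KOtBu in THF between methyl 2-(6-bromo-1H-indol-3-yl)-2-oxoacetate A1 (from 1, oxalyl chloride and methanol) and 2-(1-methyl-1H-imidazol-5-yl)acetamide A2. The amide enolate adds to the keto group, the lactam closes and water is lost.
- Step economy: the plan is convergent and sound, but its simplification is uneven. A1 is one step from 1, whereas A2 needs a one-carbon homologation at C5 of ring C over several steps, so the overall count should exceed four.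
- Mechanism: the carbon acid of A2 must be deprotonated beside more acidic N–H groups, which calls for a large excess of strong base.
- The chosen plan buys the carbon framework of ring C ready-made in 4 and uses no strong base. This alternative is also the route the first test excludes.

**Alternative 2:** Cut of the two C(sp2)–C(sp2) bonds that join ring B to rings A and C, with ring B bought ready-made as 3,4-dibromo-1H-pyrrole-2,5-dione A3.
- Forward sequence: addition–elimination of the bromomagnesium salt of 1 to A3 gives 3-bromo-4-(6-bromo-1H-indol-3-yl)-1H-pyrrole-2,5-dione A4. The key step is then a Stille coupling of A4 with 1-methyl-5-(tributylstannyl)-1H-imidazole A5.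
- Structure: A4 holds two C–Br bonds, so zerovalent palladium must choose the vinylic one on heating, exactly the situation the target tolerates least.
- Mechanism: the free imide N–H consumes organometallic reagent or demands a protecting group with two further steps. A C5-metalated ring C is prone to protodemetalation.
- A stoichiometric amount of tin is also used. In the chosen plan palladium meets the bromide only at room temperature and in competition with an iodide.

**Alternative 3:** Cut of ring C at C4–C5 and N1–C2 (closure of a heteroaromatic ring at a carbon–carbon bond).
- Forward key step: a van Leusen three-component imidazole synthesis. 4-(6-Bromo-1H-indol-3-yl)-2,5-dioxo-2,5-dihydro-1H-pyrrole-3-carbaldehyde A6 is condensed with methylamine to its N-methylaldimine A7, which reacts with tosylmethyl isocyanide and base. This sets the 1,5-pattern of ring C by construction, which is attractive.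
- Mechanism: A6 is a vinylogous tricarbonyl compound. Methylamine should attack the ring carbons or open the imide in competition with imine formation. The anion of tosylmethyl isocyanide should add to the C3=C4 Michael acceptor in the pyrrole-forming mode of the same reagent.
- Structure: the hard part, the unsymmetrical C3=C4 bond, is left untouched in A6, which itself needs several steps, while the 1,5-pattern can simply be bought.

Key step: step 3

Assumption: 1, 4, 7 and 8 are taken as commercially available; 10 is achiral, so 9 is handled as a racemate and its relative configuration has no bearing on the outcome.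

## Route

**Step 1**
Reactants: 1 6-bromo-1H-indole
Product: 3 tert-butyl 6-bromo-3-iodo-1H-indole-1-carboxylate, via 6-bromo-3-iodo-1H-indole 2 (not isolated)
Conditions: I2, KOH, DMF, rt; extractive work-up, crude 2; then Boc2O, DMAP (cat.), CH2Cl2, rt
Reagents that add atoms: iodine, [I][I]; di-tert-butyl dicarbonate (Boc2O), CC(C)(C)OC(=O)OC(=O)OC(C)(C)C
Why: Electrophilic iodination of the indolide at its most nucleophilic position C3, followed by DMAP-catalysed N-acylation. The carbamate stabilises the light- and acid-sensitive 3-iodoindole and makes C3–I more prone to oxidative addition; C6–Br is inert to both operations.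

**Step 2**
Reactants: 3 tert-butyl 6-bromo-3-iodo-1H-indole-1-carboxylate; 4 5-ethynyl-1-methyl-1H-imidazole
Product: 6 6-bromo-3-[(1-methyl-1H-imidazol-5-yl)ethynyl]-1H-indole, via N-Boc alkyne 5 (not isolated)
Conditions: PdCl2(PPh3)2 (cat.), CuI (cat.), Et3N, THF, rt, argon; filter, concentrate; then NaOMe (cat.), MeOH, rt
Reagents that add atoms: none
Why: Sonogashira coupling; at room temperature zerovalent palladium inserts into C3–I far faster than into C6–Br, so the bromide should be kept. The indole carbamate is an activated, azolide-like carbamate and is removed by methoxide-catalysed transesterification, to which the alkyne, the bromide and ring C are inert.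

**Step 3**
Reactants: 6 6-bromo-3-[(1-methyl-1H-imidazol-5-yl)ethynyl]-1H-indole; 7 carbon monoxide (two molecules are incorporated); 8 ammonia
Product: 9 (±)-trans-3-(6-bromo-1H-indol-3-yl)-4-(1-methyl-1H-imidazol-5-yl)pyrrolidine-2,5-dione
Conditions: Fe3(CO)12 (cat.), CO (20 bar), NH3 (excess), THF, 120 °C, autoclave
Reagents that add atoms: carbon monoxide (7), [C-]#[O+]; ammonia (8), N
Why: This is the iron-carbonyl-catalysed double carbonylation of an internal alkyne with ammonia, a known redox-neutral reaction type that turns diaryl alkynes into 3,4-diaryl succinimides. Ammonia breaks Fe3(CO)12 down to mononuclear zerovalent iron carbonyl species, which bind the triple bond of 6 and take up two CO ligands by migratory insertion to give a ferracyclopentenedione (maleoyl iron), in which both new C–C bonds (C2–C3 and C4–C5) are in place and necessarily cis. Attack of 8 on one acyl carbon opens the metallacycle to a (Z)-carbamoylacryloyl iron hydride, and the amide nitrogen then attacks the remaining iron acyl in a 5-exo-trig acyl substitution, which closes ring B at its second N–C(=O) bond. The two hydrogens left on iron pass to the still coordinated, electron-poor C3=C4 bond, so 9 is released and zerovalent iron returns; the atoms of 6, two 7 and one 8 add up exactly to 9. No regiochemical question arises, because the C2(=O)–N1(H)–C5(=O) unit is symmetrical and both orientations of the unsymmetrical alkyne lead to the same compound. The two new stereocentres C3 and C4 carry acidic hydrogens and should equilibrate in hot ammonia to the less crowded trans isomer (thermodynamic control); both are erased in step 4, so either diastereomer serves. The step needs chemoselectivity for the alkyne over C6–Br, secured by the reluctance of iron carbonyls to insert into aryl bromides and by the absence of palladium and nickel. It also needs tolerance of N3 of ring C and of the indole N–H, which is plausible because the catalyst already operates in a large excess of the stronger donor and nucleophile 8.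

**Step 4**
Reactants: 9 (±)-trans-3-(6-bromo-1H-indol-3-yl)-4-(1-methyl-1H-imidazol-5-yl)pyrrolidine-2,5-dione
Product: 10 didemnimide D, 3-(6-bromo-1H-indol-3-yl)-4-(1-methyl-1H-imidazol-5-yl)-1H-pyrrole-2,5-dione
Conditions: DDQ, 1,4-dioxane, rt to 60 °C
Reagents that add atoms: none
Why: DDQ dehydrogenation of a 3-(indol-3-yl)succinimide to the maleimide. Hydride abstraction from C3–H is assisted by the indole nitrogen (3-alkylideneindoleninium ion), and loss of the acidic C4–H gives the conjugated C3=C4 bond. Both stereocentres vanish, and the aryl bromide and ring C should not be touched by the quinone in the absence of acid.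

## Compound list

1 | 6-bromo-1H-indole | Brc1ccc2cc[nH]c2c1 | starting material
2 | 6-bromo-3-iodo-1H-indole | Ic1c[nH]c2cc(Br)ccc12 | intermediate
3 | tert-butyl 6-bromo-3-iodo-1H-indole-1-carboxylate | CC(C)(C)OC(=O)n1cc(I)c2ccc(Br)cc21 | intermediate
4 | 5-ethynyl-1-methyl-1H-imidazole | C#Cc1cncn1C | starting material
5 | tert-butyl 6-bromo-3-[(1-methyl-1H-imidazol-5-yl)ethynyl]-1H-indole-1-carboxylate | CC(C)(C)OC(=O)n1cc(C#Cc2cncn2C)c2ccc(Br)cc21 | intermediate
6 | 6-bromo-3-[(1-methyl-1H-imidazol-5-yl)ethynyl]-1H-indole | Cn1cncc1C#Cc1c[nH]c2cc(Br)ccc12 | intermediate
7 | carbon monoxide | [C-]#[O+] | starting material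
8 | ammonia | N | starting material
9 | (±)-trans-3-(6-bromo-1H-indol-3-yl)-4-(1-methyl-1H-imidazol-5-yl)pyrrolidine-2,5-dione (racemic, 3R*,4R*; the 3S,4S enantiomer is drawn) | Cn1cncc1[C@@H]1[C@@H](c2c[nH]c3cc(Br)ccc23)C(=O)NC1=O | intermediate
10 | didemnimide D, 3-(6-bromo-1H-indol-3-yl)-4-(1-methyl-1H-imidazol-5-yl)-1H-pyrrole-2,5-dione | Cn1cncc1C1=C(c2c[nH]c3cc(Br)ccc23)C(=O)NC1=O | target

## Step count and least certain steps

Total step count: 4. Longest linear sequence: 4 (1 to 3 to 6 to 9 to 10).

**Step 3 (key step).**
- The most likely failure is that the cycle stops after the first insertion of CO, so simple hydroaminocarbonylation of the triple bond competes with ring closure.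
- A second risk is that turnover dies because N3 of ring C occupies coordination sites on iron.
- A lesser risk is hydrodebromination at C6 by the iron hydride species of the cycle.
- The cause is the electron-rich triple bond (push from N1 of ring A), which binds less well to an electron-rich iron carbonyl fragment than a plain diaryl alkyne.
- Fallback: it sets out from 5, which is then isolated after the coupling stage of step 2 and not methanolysed, and it comes back to the route at 10.
  - 5 is submitted to the ruthenium-catalysed [2+2+1] cocyclisation of an alkyne, an isocyanate and CO (Ru3(CO)12 cat., 2,4-dimethoxybenzyl isocyanate, 7 at 1 atm, mesitylene, 130 °C).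
  - This proceeds by oxidative cyclisation on zerovalent ruthenium to an azaruthenacyclopentenone, insertion of CO and reductive elimination.
  - It should give tert-butyl 6-bromo-3-[1-(2,4-dimethoxybenzyl)-4-(1-methyl-1H-imidazol-5-yl)-2,5-dioxo-2,5-dihydro-1H-pyrrol-3-yl]-1H-indole-1-carboxylate F1 directly at the oxidation level of the target.
  - One N–C(=O) unit arrives preformed, no hydride and no free ammonia are present, and step 4 is bypassed.
  - Warm TFA with anisole then removes the 2,4-dimethoxybenzyl and Boc groups of F1 in one operation to give 10.

**Step 2.**
- Most likely to go wrong are protodeiodination of the electron-rich C3 position of 3, oxidative homocoupling of 4 at copper, and slow turnover because N3 of ring C binds copper and palladium.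
- Slow turnover would tempt heating, and with it insertion into C6–Br.
- Fallback: it sets out from 1 and comes back at 6, replacing steps 1 and 2.
  - Direct electrophilic C3–H alkynylation of 1 with 1-[(triisopropylsilyl)ethynyl]-1,2-benziodoxol-3(1H)-one (AuCl cat., Et2O, rt) should give 6-bromo-3-[(triisopropylsilyl)ethynyl]-1H-indole F2 without halogenation or N-protection.
  - TBAF in THF frees 6-bromo-3-ethynyl-1H-indole F3, which is coupled at once with 5-iodo-1-methyl-1H-imidazole (PdCl2(PPh3)2 cat., CuI cat., Et3N, rt) to give 6.
  - The roles of the partners are inverted, and the labile 3-iodoindole is avoided.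

**Step 4.**
- Most likely to go wrong is incomplete conversion, because the basic ring C ties up the quinone and its reduced form as salts or charge-transfer complexes.
- The second risk is over-oxidation of the product by oxidative C–C closure between C2 of ring A and C4 of ring C.
- Fallback: it sets out from 9 and comes back at 10, replacing hydride abstraction by an anionic sequence.
  - Exhaustive deprotonation with LiN(SiMe3)2 (excess, THF, −78 °C) and selenenylation with PhSeCl should take place at the more acidic C4, anti to the indolyl group.
  - The product should be (±)-3-(6-bromo-1H-indol-3-yl)-4-(1-methyl-1H-imidazol-5-yl)-4-(phenylselanyl)pyrrolidine-2,5-dione F4, with selenium cis to C3–H.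
  - Oxidation with H2O2 at 0 °C gives the corresponding selenoxide, (±)-3-(6-bromo-1H-indol-3-yl)-4-(1-methyl-1H-imidazol-5-yl)-4-(phenylseleninyl)pyrrolidine-2,5-dione F5.
  - F5 has the geometry needed for syn elimination and should collapse to 10 below room temperature.

## Further compounds

F1 | step 3 | tert-butyl 6-bromo-3-[1-(2,4-dimethoxybenzyl)-4-(1-methyl-1H-imidazol-5-yl)-2,5-dioxo-2,5-dihydro-1H-pyrrol-3-yl]-1H-indole-1-carboxylate | COc1ccc(CN2C(=O)C(c3cncn3C)=C(c3cn(C(=O)OC(C)(C)C)c4cc(Br)ccc34)C2=O)c(OC)c1
F2 | step 2 | 6-bromo-3-[(triisopropylsilyl)ethynyl]-1H-indole | CC(C)[Si](C#Cc1c[nH]c2cc(Br)ccc12)(C(C)C)C(C)C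
F3 | step 2 | 6-bromo-3-ethynyl-1H-indole | C#Cc1c[nH]c2cc(Br)ccc12
F4 | step 4 | (±)-3-(6-bromo-1H-indol-3-yl)-4-(1-methyl-1H-imidazol-5-yl)-4-(phenylselanyl)pyrrolidine-2,5-dione, selenium cis to C3–H | Cn1cncc1[C@@]1([Se]c2ccccc2)[C@@H](c2c[nH]c3cc(Br)ccc23)C(=O)NC1=O
F5 | step 4 | (±)-3-(6-bromo-1H-indol-3-yl)-4-(1-methyl-1H-imidazol-5-yl)-4-(phenylseleninyl)pyrrolidine-2,5-dione, selenium cis to C3–H | Cn1cncc1[C@@]1([Se](=O)c2ccccc2)[C@@H](c2c[nH]c3cc(Br)ccc23)C(=O)NC1=O
A1 | alternative 1 | methyl 2-(6-bromo-1H-indol-3-yl)-2-oxoacetate | COC(=O)C(=O)c1c[nH]c2cc(Br)ccc12
A2 | alternative 1 | 2-(1-methyl-1H-imidazol-5-yl)acetamide | Cn1cncc1CC(N)=O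
A3 | alternative 2 | 3,4-dibromo-1H-pyrrole-2,5-dione | O=C1NC(=O)C(Br)=C1Br
A4 | alternative 2 | 3-bromo-4-(6-bromo-1H-indol-3-yl)-1H-pyrrole-2,5-dione | O=C1NC(=O)C(Br)=C1c1c[nH]c2cc(Br)ccc12
A5 | alternative 2 | 1-methyl-5-(tributylstannyl)-1H-imidazole | CCCC[Sn](CCCC)(CCCC)c1cncn1C
A6 | alternative 3 | 4-(6-bromo-1H-indol-3-yl)-2,5-dioxo-2,5-dihydro-1H-pyrrole-3-carbaldehyde | O=CC1=C(c2c[nH]c3cc(Br)ccc23)C(=O)NC1=O
A7 | alternative 3 | 3-(6-bromo-1H-indol-3-yl)-4-[(E)-(methylimino)methyl]-1H-pyrrole-2,5-dione | C/N=C/C1=C(c2c[nH]c3cc(Br)ccc23)C(=O)NC1=O
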